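## The problem

Gericudranin E (17) is a (2R,3R)-dihydroflavonol. Its chroman-4-one core fuses ring C to the phloroglucinol-type ring A through C4a and C8a, and carries a 4-hydroxyphenyl group (ring B) at C2, a hydroxyl at C3 and a 4-hydroxybenzyl group at C6, between the C5 and C7 hydroxyls. The skeleton is simple, so the real tasks are two: the regiochemistry on ring A (benzyl at C6, not C8, which means deciding which of the two oxygens ortho to the aroyl carbon becomes O1) and the two adjacent stereocentres. C2 is a benzylic ether carbon that changes only if ring C opens, whereas C3 lies alpha to the C4 ketone and equilibrates to the diequatorial trans arrangement. C2 can therefore control C3, and it is the absolute configuration at C2 that a reagent or catalyst must set. The molecule does not tolerate rough treatment: base can open ring C by beta-elimination of the ring A phenoxide from the C3 enolate, the 4'-phenol can expel O1 through a quinone methide, and the electron-rich rings and the hydroxybenzyl–arene bond are sensitive to strong acid and oxidants. Five hydroxyls must also be freed at the end. The feature that allows a short route is C3: it bears oxygen and sits between the C4 carbonyl and the carbinol-type C2, so it can enter as a carbene carbon (from an aroyl diazomethane) that takes up an alcohol oxygen and an aldehyde carbon in one event. Ring C then lacks only O1–C8a, which a fluorine ortho to the ketone can supply with fixed regiochemistry.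

## Retrosynthesis

**17 back to 16 and 15 (protecting-group bonds only).** The last steps are kept to the mildest unmasking. In 16 only the C3 benzyl ether remains, and hydrogenolysis removes it under neutral conditions. 16 comes from 15, in which all four phenols are 4-nitrobenzenesulfonates. Sulfonates are preferred to alkyl ethers because of what the earlier steps need: their oxygens cannot add to a carbene, they activate ring A for substitution, and they cannot shift to a neighbouring enolate. The nitro variant is chosen over a tosylate because it is cleaved by a soft, weakly basic thiolate rather than by hydroxide. The forward steps must cleave four sulfonates without enolising C3 and must debenzylate only after the nitro groups are gone.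

**15 back to 14 (cut O1–C8a).** Ring C is opened at the aryl ether bond, giving an open-chain alpha-benzyloxy beta-hydroxy ketone with fluorine at C8a. The neighbouring cut, O1–C2 (displacement or oxa-Michael addition by a C8a phenol), would need a free phenol next to a second ortho oxygen at C5, which leaves the C6/C8 regiochemistry open, and a conjugate closure would form C2 without control. With fluorine at C8a the site of closure is fixed, the carbinol C–O bond is never broken, and the anti adduct maps onto the trans ring. The forward reaction must make the alkoxide attack C8a faster than it fragments by retro-aldol.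

**14 back to 10, 12 and 13 (cut C2–C3 and C3–O).** This is the central simplification: 14 falls into the aroyl diazomethane 10, the ring B aldehyde 12 and benzyl alcohol 13. An auxiliary-based glycolate aldol would set the same centres but needs extra steps to attach and remove the auxiliary and to build the aryl ketone. Dihydroxylation of a chalcone gives the syn diol, which is the wrong relative configuration for a closure with retention. The forward reaction must do three things:
- the carbene must be captured by 13 and by nothing inside 10;
- the resulting oxonium ylide must add to 12 before it collapses to the O–H insertion product;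
- a chiral phosphoric acid must choose the aldehyde face and the anti relationship.

For this reason 10 carries fluorine and a sulfonate, not ethers, beside the ketone, and 12 carries an electron-withdrawing sulfonyloxy group.

**10 back to 8 and 7; 12 back to 11 (C=N2 and O–S bonds).** The diazo group is installed on the methyl ketone 8 by detrifluoroacetylative diazo transfer, which avoids an acid chloride on a doubly ortho-substituted ring. 8 is the tris-sulfonate of triol 7, and 12 is the sulfonate of 4-hydroxybenzaldehyde 11. Both sulfonylations are routine; the only demand is that the hindered, hydrogen-bonded hydroxyl ortho to the acetyl group in 7 reacts fully.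

**7 back to 6 and 4 (cut C4–C4a).** 7 is the demethylation product of 6, and the acetyl group of 6 is introduced on the fluoroarene 4 through the aryllithium 5. The two C–H bonds of 4 that lie between fluorine and methoxy are equivalent and the most acidic, so directed metalation gives one regioisomer. A Friedel–Crafts acylation would have to discriminate between the two arenes. Demethylation is placed after the skeleton is complete and before any sensitive group exists.

**4 back to 3, 1 and 2 (cut the bond between the benzylic carbon and the hydroxyphenyl ring).** The diarylmethane 4 comes from carbinol 3 by ionic hydrogenation, and 3 from aldehyde 1 and Grignard reagent 2, both commercial. Because the aldehyde carbon of 1 lies between the two methoxy groups and para to fluorine, the benzyl group is fixed at the future C6 and fluorine at the future C8a from the first step. Direct benzylation of a resorcinol could not guarantee this.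

## Roads not taken

**Alternative 1:** The cut is O1–C8a together with C4a–C5, so ring A is not bought but folded from a masked polyketide chain. In the forward key step an acyclic hydroxy-diketone ending in a dioxinone is treated with acid and then heated. The C2 hydroxyl condenses with the C8a ketone to close ring C, and the acylketene released from the dioxinone acylates C4a to close ring A, giving the tri-O-benzyl compound A1.
- Merits: two rings form in one operation, the benzyl group is placed by the dioxinone, both ring A phenols appear free, and one hydrogenolysis finishes the synthesis. Acylketene aromatisations of this kind are established, which the chosen plan cannot claim for its key step.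
- Weak points: the acyclic precursor must already hold both stereocentres, so an asymmetric aldol is still needed. These centres then sit in a beta-hydroxy ketone chain with several enolisable positions that must survive acid and the heat of the retro-cycloaddition. Dehydration, retro-aldol, epimerisation alpha to the ketone and alternative cyclisation modes all threaten, and the chain is long to assemble.
- Comparison: this road is better in precedent and in the final deprotection. The chosen plan answers with a purchased aromatic ring A, a shorter sequence, and stereocentres that are formed late and never exposed to hot acid.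

**Alternative 2:** Here ring A is cut at C8–C8a, C5–C6, C7–C8 and C4a–C5 and built by a Danheiser benzannulation on a preformed, enantiopure dihydropyranone (ring C). In the forward key step a diazomethyl ketone on C8a undergoes Wolff rearrangement to a vinylketene, which adds a siloxyalkyne bearing the benzyl group. Four-electron opening and six-electron closure of the cyclobutenone then give the silyl-protected compound A2.
- Merits: the polarised alkyne fixes the ring A regiochemistry by construction, the C5 hydroxyl emerges free, and the reaction class is known. In ring A regiocontrol this road is at least as good as the chosen one.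
- Weak points: the chiral dihydropyranone with its diazo ketone needs a multistep synthesis. Its enone chromophore absorbs under irradiation, so cycloaddition of the enone with the alkyne can compete, and its C3 centre is alpha to a ketone during a photochemical or thermal step. Four silyl ethers must finally be removed with fluoride, which is basic enough to endanger ring C.
- Comparison: the chosen plan gets the same regiocontrol from one fluorine atom placed by the symmetry of 4, and needs fewer steps. It pays with a key step that has no direct precedent.

**Alternative 3:** The cut is O1–C8a and C4–C4a: a ring A aryne is joined to an anti alpha-benzyloxy beta-hydroxy ester. In the forward key step CsF releases the aryne from a silyl triflate; the alkoxide adds at C8a and the aryl anion at C4a acylates on the ester, closing ring C to give the penta-O-benzyl compound A3.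
- Merits: the stereocentres are set beforehand by reliable aldol chemistry, the C5 alkoxy group directs the alkoxide to the distal aryne carbon as required, and a single hydrogenolysis removes all five benzyl groups. Both the stereocontrol and the endgame are better founded than in the chosen plan.
- Weak points: the aryne precursor is a hexasubstituted benzene that needs a long, regiocontrolled synthesis. Under fluoride the hydroxy ester alkoxide can fragment by retro-aldol, the aryl anion can be protonated before it acylates, and the ester alpha-centre can epimerise.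
- Comparison: the chosen plan forms the same O1–C8a bond by substitution at an aryl fluoride under stoichiometric control, from a far simpler ring A building block, and makes C2–C3 and both centres in one step.

Key step: step 8

Remark: Ns stands for 4-nitrobenzenesulfonyl and TRIP for 3,3'-bis(2,4,6-triisopropylphenyl)-1,1'-binaphthyl-2,2'-diyl hydrogen phosphate. Whichever enantiomer of the acid gives the (2R,3R) adduct would be used.

## Route

Step 1
Reactants: 1 4-fluoro-2,6-dimethoxybenzaldehyde; 2 4-methoxyphenylmagnesium bromide
Product: 3 (4-fluoro-2,6-dimethoxyphenyl)(4-methoxyphenyl)methanol (racemic)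
Conditions: THF, 0 °C to rt; aq NH4Cl
Reagents that add atoms: none
Why: Grignard addition of an aryl nucleophile to an aromatic aldehyde; the flanking methoxy groups chelate magnesium and do not block attack. The carbinol centre forms as a racemate and is removed in step 2.

Step 2
Reactants: 3 (4-fluoro-2,6-dimethoxyphenyl)(4-methoxyphenyl)methanol
Product: 4 5-fluoro-1,3-dimethoxy-2-(4-methoxybenzyl)benzene
Conditions: Et3SiH, CF3CO2H, CH2Cl2, 0 °C to rt
Reagents that add atoms: none
Why: Ionic hydrogenation: the acid ionises the doubly activated diarylmethanol to a diarylmethyl cation, which Et3SiH reduces; the aryl fluoride and methyl ethers are inert.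

Step 3
Reactants: 4 5-fluoro-1,3-dimethoxy-2-(4-methoxybenzyl)benzene
Product: 6 1-[6-fluoro-2,4-dimethoxy-3-(4-methoxybenzyl)phenyl]ethanone, via the aryllithium 5 (not isolated)
Conditions: n-BuLi, THF, −78 °C; then MeC(O)N(OMe)Me, −78 to 0 °C; aq NH4Cl
Reagents that add atoms: N-methoxy-N-methylacetamide, CC(=O)N(C)OC
Why: Directed ortho-metalation followed by Weinreb ketone synthesis: the two equivalent C–H bonds between fluorine and methoxy are the most acidic in 4, so one aryllithium forms, and at −78 °C it should not lose LiF. The chelated adduct of the Weinreb amide prevents over-addition and enolisation until work-up.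

Step 4
Reactants: 6 1-[6-fluoro-2,4-dimethoxy-3-(4-methoxybenzyl)phenyl]ethanone
Product: 7 1-[6-fluoro-2,4-dihydroxy-3-(4-hydroxybenzyl)phenyl]ethanone
Conditions: BBr3, CH2Cl2, −78 °C to rt; then MeOH/H2O
Reagents that add atoms: none
Why: Lewis-acid cleavage of three aryl methyl ethers with BBr3; the aryl fluoride, the ketone and the diarylmethane should be unaffected at or below room temperature. The demethylation is placed before any sensitive functionality exists.

Step 5
Reactants: 7 1-[6-fluoro-2,4-dihydroxy-3-(4-hydroxybenzyl)phenyl]ethanone
Product: 8 1-{6-fluoro-2,4-bis[(4-nitrophenyl)sulfonyloxy]-3-[4-((4-nitrophenyl)sulfonyloxy)benzyl]phenyl}ethanone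
Conditions: 4-O2NC6H4SO2Cl (3.6 equiv), Et3N, DMAP (cat.), CH2Cl2, 0 °C to rt
Reagents that add atoms: 4-nitrobenzenesulfonyl chloride, O=[N+]([O-])c1ccc(cc1)S(=O)(=O)Cl
Why: O-Sulfonylation of phenols with amine/DMAP catalysis; DMAP is there for the hindered, hydrogen-bonded hydroxyl ortho to the acetyl group. The sulfonates make every phenolic oxygen non-nucleophilic and electron-poor, as steps 8 and 9 require. An intramolecular sulfonyl shift to the ketone enolate is geometrically barred, because in-line displacement at sulfur cannot pass through a six-membered ring.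

Step 6
Reactants: 8 1-{6-fluoro-2,4-bis[(4-nitrophenyl)sulfonyloxy]-3-[4-((4-nitrophenyl)sulfonyloxy)benzyl]phenyl}ethanone
Product: 10 2-diazo-1-{6-fluoro-2,4-bis[(4-nitrophenyl)sulfonyloxy]-3-[4-((4-nitrophenyl)sulfonyloxy)benzyl]phenyl}ethanone, via the trifluoromethyl diketone 9 (not isolated)
Conditions: LiN(SiMe3)2, THF, −78 °C; CF3CO2CH2CF3; then 4-AcNHC6H4SO2N3, Et3N, H2O, MeCN, rt
Reagents that add atoms: 4-acetamidobenzenesulfonyl azide, CC(=O)Nc1ccc(cc1)S(=O)(=O)N=[N+]=[N-]
Why: Detrifluoroacetylative diazo transfer: the kinetic lithium enolate is C-trifluoroacetylated (Claisen condensation) to 9, and the activated diketone undergoes Regitz-type diazo transfer with loss of the trifluoroacetyl group as an N-acyl sulfonamide. The sequence avoids an acid chloride on the doubly ortho-substituted ring and runs at a temperature where the amide base and the enolate should leave the sulfonates alone.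

Step 7
Reactants: 11 4-hydroxybenzaldehyde
Product: 12 4-formylphenyl 4-nitrobenzenesulfonate
Conditions: 4-O2NC6H4SO2Cl, Et3N, CH2Cl2, 0 °C
Reagents that add atoms: 4-nitrobenzenesulfonyl chloride, O=[N+]([O-])c1ccc(cc1)S(=O)(=O)Cl
Why: O-Sulfonylation of a phenol; the sulfonyloxy group is electron-withdrawing, unlike an ether, and raises the electrophilicity of the aldehyde for step 8.

Step 8
Reactants: 10 2-diazo-1-{6-fluoro-2,4-bis[(4-nitrophenyl)sulfonyloxy]-3-[4-((4-nitrophenyl)sulfonyloxy)benzyl]phenyl}ethanone; 12 4-formylphenyl 4-nitrobenzenesulfonate; 13 benzyl alcohol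
Product: 14 (2R,3R)-2-(benzyloxy)-1-{6-fluoro-2,4-bis[(4-nitrophenyl)sulfonyloxy]-3-[4-((4-nitrophenyl)sulfonyloxy)benzyl]phenyl}-3-hydroxy-3-{4-[(4-nitrophenyl)sulfonyloxy]phenyl}propan-1-one
Conditions: Rh2(OAc)4 (2 mol %), TRIP (10 mol %, using the enantiomer that gives (2R,3R)-14), 4 Å MS, CH2Cl2, −20 °C; 10 added over 2 h to 12 and 13
Reagents that add atoms: none
Why: Proposed new method: Rh2(OAc)4 converts 10 into a rhodium carbene at the future C3; benzyl alcohol adds to it to give a protic oxonium ylide, an enol equivalent, and the phosphoric acid, hydrogen-bonded to this enol and to aldehyde 12 at once, directs an aldol-type C–C bond formation to the aldehyde carbon (future C2) before the 1,2-proton shift can complete a plain O–H insertion. The closest known reaction type is the Rh2(OAc)4/chiral phosphoric acid co-catalysed three-component coupling of aryldiazoacetates with alcohols and aldehydes or imines by trapping of oxonium ylides; a terminal aroyl diazomethane with this aldehyde is new. No ring is closed. Both stereocentres arise in the C–C bond-forming event: the chiral phosphate pocket selects the face of the aldehyde (the carbinol carbon of 14, later C2), and the anti relationship follows from the closed, doubly hydrogen-bonded arrangement of the (Z)-enol and the aldehyde. The step needs chemoselectivity for alcohol capture and aldol trapping; 10 has no ether oxygen, hydroxyl or alpha-oxy C–H within reach of the carbene (fluorine and a sulfonate flank the ketone), so neither an internal oxonium ylide nor C–H insertion should compete, and the sulfonyloxy group makes 12 a better trap than a 4-alkoxybenzaldehyde. If the anti/syn ratio is modest, only the carbinol centre is indispensable, because C3 of the later flavanone can be equilibrated to the trans isomer.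

Step 9
Reactants: 14 (2R,3R)-2-(benzyloxy)-1-{6-fluoro-2,4-bis[(4-nitrophenyl)sulfonyloxy]-3-[4-((4-nitrophenyl)sulfonyloxy)benzyl]phenyl}-3-hydroxy-3-{4-[(4-nitrophenyl)sulfonyloxy]phenyl}propan-1-one
Product: 15 (2R,3R)-3-(benzyloxy)-5,7-bis[(4-nitrophenyl)sulfonyloxy]-6-[4-((4-nitrophenyl)sulfonyloxy)benzyl]-2-{4-[(4-nitrophenyl)sulfonyloxy]phenyl}chroman-4-one
Conditions: NaH (1.05 equiv), THF, 0 °C
Reagents that add atoms: none
Why: Intramolecular nucleophilic aromatic substitution (addition–elimination): the sodium alkoxide attacks the fluorine-bearing C8a, activated by the ortho ketone and two meta sulfonyloxy groups, and closes the six-membered ring C. The carbinol C–O bond is not broken, so its configuration is retained and the anti adduct gives the 2,3-trans flavanone; fluoride, not the hindered C5 sulfonate, is the leaving group (element effect), which fixes the benzyl group at C6. The stoichiometric base ends as NaF, so no base remains to enolise the product.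

Step 10
Reactants: 15 (2R,3R)-3-(benzyloxy)-5,7-bis[(4-nitrophenyl)sulfonyloxy]-6-[4-((4-nitrophenyl)sulfonyloxy)benzyl]-2-{4-[(4-nitrophenyl)sulfonyloxy]phenyl}chroman-4-one
Product: 16 (2R,3R)-3-(benzyloxy)-5,7-dihydroxy-6-(4-hydroxybenzyl)-2-(4-hydroxyphenyl)chroman-4-one
Conditions: PhSNa (4.5 equiv), DMF, 0 °C to rt, argon; aq NH4Cl
Reagents that add atoms: none
Why: Thiolate cleavage of 4-nitrobenzenesulfonates (Fukuyama-type ipso substitution): the thiolate adds to the sulfonyl-bearing carbon of the nitroarene, the Meisenheimer adduct expels the aryl sulfite, and loss of SO2 frees each phenoxide. The soft, weakly basic thiolate should not enolise C3, and each phenoxide formed on ring A further deactivates the ketone, so both stereocentres should survive.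

Step 11
Reactants: 16 (2R,3R)-3-(benzyloxy)-5,7-dihydroxy-6-(4-hydroxybenzyl)-2-(4-hydroxyphenyl)chroman-4-one
Product: 17 gericudranin E, (2R,3R)-3,5,7-trihydroxy-6-(4-hydroxybenzyl)-2-(4-hydroxyphenyl)chroman-4-one
Conditions: H2 (1 atm), Pd(OH)2/C, EtOAc–MeOH, rt
Reagents that add atoms: none
Why: Catalytic hydrogenolysis of a benzyl ether; with the nitroarenes gone nothing else should be reduced, and the hydrogen-bonded aryl ketone and both stereocentres are untouched.

## Compound list

1 | 4-fluoro-2,6-dimethoxybenzaldehyde | COc1cc(F)cc(OC)c1C=O | starting material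
2 | 4-methoxyphenylmagnesium bromide | COc1ccc([Mg]Br)cc1 | starting material
3 | (4-fluoro-2,6-dimethoxyphenyl)(4-methoxyphenyl)methanol (racemic) | COc1ccc(cc1)C(O)c1c(OC)cc(F)cc1OC | intermediate
4 | 5-fluoro-1,3-dimethoxy-2-(4-methoxybenzyl)benzene | COc1ccc(Cc2c(OC)cc(F)cc2OC)cc1 | intermediate
5 | [6-fluoro-2,4-dimethoxy-3-(4-methoxybenzyl)phenyl]lithium | [Li]c1c(F)cc(OC)c(Cc2ccc(OC)cc2)c1OC | intermediate
6 | 1-[6-fluoro-2,4-dimethoxy-3-(4-methoxybenzyl)phenyl]ethanone | CC(=O)c1c(F)cc(OC)c(Cc2ccc(OC)cc2)c1OC | intermediate
7 | 1-[6-fluoro-2,4-dihydroxy-3-(4-hydroxybenzyl)phenyl]ethanone | CC(=O)c1c(F)cc(O)c(Cc2ccc(O)cc2)c1O | intermediate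
8 | 1-{6-fluoro-2,4-bis[(4-nitrophenyl)sulfonyloxy]-3-[4-((4-nitrophenyl)sulfonyloxy)benzyl]phenyl}ethanone | CC(=O)c1c(F)cc(OS(=O)(=O)c2ccc(cc2)[N+](=O)[O-])c(Cc2ccc(OS(=O)(=O)c3ccc(cc3)[N+](=O)[O-])cc2)c1OS(=O)(=O)c1ccc(cc1)[N+](=O)[O-] | intermediate
9 | 4,4,4-trifluoro-1-{6-fluoro-2,4-bis[(4-nitrophenyl)sulfonyloxy]-3-[4-((4-nitrophenyl)sulfonyloxy)benzyl]phenyl}butane-1,3-dione | O=C(CC(=O)C(F)(F)F)c1c(F)cc(OS(=O)(=O)c2ccc(cc2)[N+](=O)[O-])c(Cc2ccc(OS(=O)(=O)c3ccc(cc3)[N+](=O)[O-])cc2)c1OS(=O)(=O)c1ccc(cc1)[N+](=O)[O-] | intermediate
10 | 2-diazo-1-{6-fluoro-2,4-bis[(4-nitrophenyl)sulfonyloxy]-3-[4-((4-nitrophenyl)sulfonyloxy)benzyl]phenyl}ethanone | [N-]=[N+]=CC(=O)c1c(F)cc(OS(=O)(=O)c2ccc(cc2)[N+](=O)[O-])c(Cc2ccc(OS(=O)(=O)c3ccc(cc3)[N+](=O)[O-])cc2)c1OS(=O)(=O)c1ccc(cc1)[N+](=O)[O-] | intermediate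
11 | 4-hydroxybenzaldehyde | O=Cc1ccc(O)cc1 | starting material
12 | 4-formylphenyl 4-nitrobenzenesulfonate | O=Cc1ccc(OS(=O)(=O)c2ccc(cc2)[N+](=O)[O-])cc1 | intermediate
13 | benzyl alcohol | OCc1ccccc1 | starting material
14 | (2R,3R)-2-(benzyloxy)-1-{6-fluoro-2,4-bis[(4-nitrophenyl)sulfonyloxy]-3-[4-((4-nitrophenyl)sulfonyloxy)benzyl]phenyl}-3-hydroxy-3-{4-[(4-nitrophenyl)sulfonyloxy]phenyl}propan-1-one | O[C@H](c1ccc(OS(=O)(=O)c2ccc(cc2)[N+](=O)[O-])cc1)[C@H](C(=O)c1c(F)cc(OS(=O)(=O)c2ccc(cc2)[N+](=O)[O-])c(Cc2ccc(OS(=O)(=O)c3ccc(cc3)[N+](=O)[O-])cc2)c1OS(=O)(=O)c1ccc(cc1)[N+](=O)[O-])OCc1ccccc1 | intermediate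
15 | (2R,3R)-3-(benzyloxy)-5,7-bis[(4-nitrophenyl)sulfonyloxy]-6-[4-((4-nitrophenyl)sulfonyloxy)benzyl]-2-{4-[(4-nitrophenyl)sulfonyloxy]phenyl}chroman-4-one | O=C1c2c(cc(OS(=O)(=O)c3ccc(cc3)[N+](=O)[O-])c(Cc3ccc(OS(=O)(=O)c4ccc(cc4)[N+](=O)[O-])cc3)c2OS(=O)(=O)c2ccc(cc2)[N+](=O)[O-])O[C@H](c2ccc(OS(=O)(=O)c3ccc(cc3)[N+](=O)[O-])cc2)[C@H]1OCc1ccccc1 | intermediate
16 | (2R,3R)-3-(benzyloxy)-5,7-dihydroxy-6-(4-hydroxybenzyl)-2-(4-hydroxyphenyl)chroman-4-one | O=C1c2c(cc(O)c(Cc3ccc(O)cc3)c2O)O[C@H](c2ccc(O)cc2)[C@H]1OCc1ccccc1 | intermediate
17 | gericudranin E, (2R,3R)-3,5,7-trihydroxy-6-(4-hydroxybenzyl)-2-(4-hydroxyphenyl)chroman-4-one | O=C1c2c(cc(O)c(Cc3ccc(O)cc3)c2O)O[C@H](c2ccc(O)cc2)[C@H]1O | target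

## Step count and least certain steps

Total: 11 steps. Longest linear sequence: 10 steps (steps 1–6 and 8–11); step 7 is a one-step side branch.

**Step 8 (key step, proposed new method).** The oxonium ylide may transfer its proton before it meets the aldehyde, giving plain O–H insertion. The phosphate may discriminate poorly between the aldehyde faces with a ketone-derived enol. Carbene dimerisation or acid-induced decomposition of the diazo ketone may consume 10. Fallback with known chemistry, setting out from 10 and returning at 15:
- Rh2(OAc)4-catalysed O–H insertion of benzyl alcohol alone would give the benzyloxymethyl ketone F1.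
- Its boron enolate (c-Hex2BCl, Et3N) would add to 12 to give the aldol as a stereoisomer mixture F2.
- Dess–Martin oxidation would give the 2-benzyloxy-1,3-diketone F3.
- Noyori asymmetric transfer hydrogenation (RuCl(p-cymene)[TsDPEN] as the enantiomer matched to the required carbinol configuration, HCO2H/Et3N) should reduce only the unhindered ring B ketone, the doubly ortho-substituted ring A ketone being shielded. The rapidly enolising centre between the carbonyls permits dynamic kinetic resolution, giving the (3R)-alcohol F4, whose anti isomer is 14.
- Ring closure as in step 9, with amine-mediated equilibration at the enolisable C3 if the syn isomer prevails, would lead to 15.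

**Step 9.** The sodium aldolate may fragment by retro-aldol or lose water toward the enone before it cyclises. The product may be enolised by unreacted alkoxide and open by beta-elimination of the ring A phenoxide. Attack at C5 with loss of sulfonate would erode the regiochemistry. Fallback from 14 to 15: silylation (Me3SiOTf, 2,6-lutidine) would give the trimethylsilyl ether F5. Catalytic anhydrous fluoride (tetrabutylammonium difluorotriphenylsilicate, THF, low temperature) would then release the alkoxide only in stationary amounts; each ring closure regenerates fluoride, so no stoichiometric base is ever present.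

**Step 6.** The amide base or the enolate may attack a sulfonate, or trifluoroacetylation of the hindered, twisted enolate may stay incomplete. Fallback from 8 to 10: alpha-bromination (PhNMe3Br3, THF) would give the bromomethyl ketone F6. Treatment with N,N'-ditosylhydrazine and DBU (diazo synthesis from bromoacetyl compounds) would then give 10 without a ketone enolate.

**Step 10.** The thiolate may substitute at a ring carbon of the chromanone (C–O instead of S–C cleavage), or ring C may open before the ring A sulfonates are off. Fallback from 15 to 16: aminolysis at sulfur with pyrrolidine in MeCN, a different cleavage mode that transfers the sulfonyl groups to nitrogen and uses no thiolate; no new compound arises (F0).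

**Step 3.** Deprotonation at the diarylmethane CH2 or loss of LiF to an aryne may compete with ortho-lithiation. Fallback from 4 to 6: Friedel–Crafts acetylation (AcCl, SnCl4, CH2Cl2, −20 °C) at the ring A position ortho to fluorine and para to methoxy, the most activated site of 4; no new compound arises (F0).

## Further compounds

F1 | step 8 | 2-(benzyloxy)-1-{6-fluoro-2,4-bis[(4-nitrophenyl)sulfonyloxy]-3-[4-((4-nitrophenyl)sulfonyloxy)benzyl]phenyl}ethanone | O=C(COCc1ccccc1)c1c(F)cc(OS(=O)(=O)c2ccc(cc2)[N+](=O)[O-])c(Cc2ccc(OS(=O)(=O)c3ccc(cc3)[N+](=O)[O-])cc2)c1OS(=O)(=O)c1ccc(cc1)[N+](=O)[O-]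
F2 | step 8 | 2-(benzyloxy)-1-{6-fluoro-2,4-bis[(4-nitrophenyl)sulfonyloxy]-3-[4-((4-nitrophenyl)sulfonyloxy)benzyl]phenyl}-3-hydroxy-3-{4-[(4-nitrophenyl)sulfonyloxy]phenyl}propan-1-one, mixture of stereoisomers | OC(c1ccc(OS(=O)(=O)c2ccc(cc2)[N+](=O)[O-])cc1)C(C(=O)c1c(F)cc(OS(=O)(=O)c2ccc(cc2)[N+](=O)[O-])c(Cc2ccc(OS(=O)(=O)c3ccc(cc3)[N+](=O)[O-])cc2)c1OS(=O)(=O)c1ccc(cc1)[N+](=O)[O-])OCc1ccccc1
F3 | step 8 | 2-(benzyloxy)-1-{6-fluoro-2,4-bis[(4-nitrophenyl)sulfonyloxy]-3-[4-((4-nitrophenyl)sulfonyloxy)benzyl]phenyl}-3-{4-[(4-nitrophenyl)sulfonyloxy]phenyl}propane-1,3-dione | O=C(c1ccc(OS(=O)(=O)c2ccc(cc2)[N+](=O)[O-])cc1)C(C(=O)c1c(F)cc(OS(=O)(=O)c2ccc(cc2)[N+](=O)[O-])c(Cc2ccc(OS(=O)(=O)c3ccc(cc3)[N+](=O)[O-])cc2)c1OS(=O)(=O)c1ccc(cc1)[N+](=O)[O-])OCc1ccccc1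
F4 | step 8 | (3R)-2-(benzyloxy)-1-{6-fluoro-2,4-bis[(4-nitrophenyl)sulfonyloxy]-3-[4-((4-nitrophenyl)sulfonyloxy)benzyl]phenyl}-3-hydroxy-3-{4-[(4-nitrophenyl)sulfonyloxy]phenyl}propan-1-one, configuration at C2 not specified | O[C@H](c1ccc(OS(=O)(=O)c2ccc(cc2)[N+](=O)[O-])cc1)C(C(=O)c1c(F)cc(OS(=O)(=O)c2ccc(cc2)[N+](=O)[O-])c(Cc2ccc(OS(=O)(=O)c3ccc(cc3)[N+](=O)[O-])cc2)c1OS(=O)(=O)c1ccc(cc1)[N+](=O)[O-])OCc1ccccc1
F5 | step 9 | (2R,3R)-2-(benzyloxy)-1-{6-fluoro-2,4-bis[(4-nitrophenyl)sulfonyloxy]-3-[4-((4-nitrophenyl)sulfonyloxy)benzyl]phenyl}-3-{4-[(4-nitrophenyl)sulfonyloxy]phenyl}-3-(trimethylsilyloxy)propan-1-one | C[Si](C)(C)O[C@H](c1ccc(OS(=O)(=O)c2ccc(cc2)[N+](=O)[O-])cc1)[C@H](C(=O)c1c(F)cc(OS(=O)(=O)c2ccc(cc2)[N+](=O)[O-])c(Cc2ccc(OS(=O)(=O)c3ccc(cc3)[N+](=O)[O-])cc2)c1OS(=O)(=O)c1ccc(cc1)[N+](=O)[O-])OCc1ccccc1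
F6 | step 6 | 2-bromo-1-{6-fluoro-2,4-bis[(4-nitrophenyl)sulfonyloxy]-3-[4-((4-nitrophenyl)sulfonyloxy)benzyl]phenyl}ethanone | BrCC(=O)c1c(F)cc(OS(=O)(=O)c2ccc(cc2)[N+](=O)[O-])c(Cc2ccc(OS(=O)(=O)c3ccc(cc3)[N+](=O)[O-])cc2)c1OS(=O)(=O)c1ccc(cc1)[N+](=O)[O-]
F0 | step 10 | none | none
F0 | step 3 | none | none
A1 | alternative 1 | 3,4',4''-tri-O-benzyl gericudranin E | O=C1c2c(cc(O)c(Cc3ccc(OCc4ccccc4)cc3)c2O)O[C@H](c2ccc(OCc3ccccc3)cc2)[C@H]1OCc1ccccc1
A2 | alternative 2 | 3-O-tert-butyldimethylsilyl-7,4',4''-tri-O-triisopropylsilyl gericudranin E | O=C1c2c(cc(O[Si](C(C)C)(C(C)C)C(C)C)c(Cc3ccc(O[Si](C(C)C)(C(C)C)C(C)C)cc3)c2O)O[C@H](c2ccc(O[Si](C(C)C)(C(C)C)C(C)C)cc2)[C@H]1O[Si](C)(C)C(C)(C)C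
A3 | alternative 3 | 3,5,7,4',4''-penta-O-benzyl gericudranin E | O=C1c2c(cc(OCc3ccccc3)c(Cc3ccc(OCc4ccccc4)cc3)c2OCc2ccccc2)O[C@H](c2ccc(OCc3ccccc3)cc2)[C@H]1OCc1ccccc1
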